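## Structural features

The target, (R)-8-hydroxy-3-(11-hydroxyundecyl)-6-methoxyisochroman-1-one, is a 3,4-dihydroisocoumarin: benzene ring A is fused along C4a–C8a to the six-membered lactone ring B (C1 carbonyl, O2, C3, C4). Ring A is a 1,2,3,5-tetrasubstituted benzene with two different oxygens, a methyl ether at C6 and a free phenol at C8 peri to the lactone carbonyl; C5 and C7 carry hydrogen. The only stereocentre is C3 (R; O2 > C4 > chain C1′ > H). It has no stereogenic neighbour, lies between two methylene groups (C4 and C1′) and carries an unbranched eleven-carbon chain ending in a primary alcohol. The sensitive groups are the lactone (opened by hydroxide or alkoxide), the free phenol and the primary alcohol; in the intermediates the 4-methoxy-2-pyranone accepts electrophiles at its C3 and the bromoalkynoate accepts nucleophiles. The real difficulty is control, not size: a regiodefined arene with two differentiated meta oxygens, and a carbinol centre whose two carbon substituents differ only beyond their first methylene. The key step uses the fact that C5–H, C6–OMe, C7–H, C4a and C4 already exist, in the right order, as C5, C4, C3, C6 and the methyl group of 4-methoxy-6-methyl-2-pyranone. The four atoms C4–C3–O2–C1 of ring B then serve as the tether that delivers an alkyne (the future C8a and C8) to that diene, so rings A and B form in one operation.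

## Logic of the disconnections

**16 to 15.** The O–Si bond of the primary alcohol is cut last. The chain hydroxyl must be masked through the organolithium, oxidation, acylation and thermal steps, and a silyl ether comes off under acid that leaves the lactone closed. The forward step needs only an acid without a nucleophilic alcohol as solvent.

**15 to 13 (through 14).** The C8–O bond is traded for C8–Br. An oxygen cannot sit on the alkyne terminus without making it a push-pull alkyne and a poor dienophile, whereas bromine keeps it electron-poor and is a handle at exactly C8. The forward demand is a C–Br to C–B to C–O exchange that spares the lactone and the silyl ether, run in one pot so that the handle costs a single step.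

**13 to 11 (through 12).** Cutting C4a–C8a and C7–C8 and restoring the CO2 bridge dismantles both rings at once. Ring A returns to a 4-methoxy-2-pyranone and ring B to an open ester whose alkyne is held four atoms from the diene. This is the largest gain in the plan: two rings and the full substitution pattern of ring A come from one acyclic-ester precursor with no new stereocentre. The forward step needs the ester to reach its lactone-like rotamer, cyclisation to beat dimerisation, and 11 to survive the heat. The skeleton and the bromine of 11 are kept; two refinements are that the halogen is put on the acid before esterification, and that 11 is formed and handled without base.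

**11 to 8 and 10; 10 to 9.** The ester C1–O2 bond is cut to a secondary alcohol and a bromoalkynoic acid. Brominating after esterification would put electrophilic bromine in contact with the nucleophilic C3 of the pyranone, so the C–Br bond is made on 9 first. The forward esterification must be near neutral, because the C4 methylene of 11 is acidic and its acyloxy group is a good leaving group.

**8 to 7 to 6.** The C3–H bond is cut to a ketone so that the stereocentre is set by catalyst-controlled reduction; 7 comes from racemic 6 by oxidation. This removes the only stereochemical problem from the carbon–carbon bond formation. The demand is facial discrimination between two methylene-flanked sides, the weakest point before the key step. Direct acylation of 5 at the ketone level would save a step, but it exposes 5 to a product more acidic than its precursor. The aldehyde addition is the more dependable reaction of 5, so the redox detour is accepted.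

**6 to 4 (through 5) and 3.** The C3–C4 bond is cut between the pyranone methyl carbon and an aldehyde carbon. This splits the molecule into the complete ring A precursor and the complete chain. The forward step needs deprotonation at the methyl group and not at the ring or by addition to C2.

**3 to 2 to 1.** The aldehyde is reached by oxidation level and one O–Si bond from a symmetric C12 diol. The only demand is monoprotection of two equivalent hydroxyls.

## Other disconnections considered

**Alternative 1:** The cut is the O2–C3 bond of ring B, with a vinyl group in place of the chain. In the forward direction 2-(buta-2,3-dien-1-yl)-4,6-dimethoxybenzoic acid A1 would be cycloisomerised with [Rh(cod)Cl]2 and a DIOP-type diphosphine. The carboxylate adds to the allene carbon nearer the ring and gives (S)-6,8-dimethoxy-3-vinylisochroman-1-one A2. The S label of A2 is the same spatial arrangement as R in the target, because the vinyl carbon outranks C4. Cross-metathesis of A2 with undec-10-en-1-ol A3 (second-generation Grubbs catalyst), hydrogenation and cleavage of the C8 methyl ether with BCl3 would finish the synthesis.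
- In favour: ring A is bought, the step is an isomerisation with no by-product, and stereocentre and lactone are made together. The chain alcohol needs no protecting group. In these respects it is better than the chosen plan.
- Against: A1 needs several steps of ortho functionalisation and allene installation. The enantioselectivity of a six-membered lactonisation depends on the ligand and is not assured. The allylic-ester alkene of A2 is a sluggish metathesis partner. The two aryl oxygens are only differentiated at the end by a peri-selective demethylation.
- Comparison: structurally the chosen plan builds the OMe/OH difference in, while the alternative relies on the carbonyl-directed demethylation, which is dependable, so this is about equal. Mechanistically an organometallic π-allyl pathway under ligand control is set against a thermal pericyclic step with no stereochemical demand; the stereochemical risk of the alternative is comparable to that of step 5. In step count the alternative needs three operations after its key step against two here, and the totals should be similar.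

**Alternative 2:** The cuts are C4a–C5 and C8–C8a. Methyl (R)-5,16-bis[(tert-butyldimethylsilyl)oxy]hexadec-2-ynoate A4 would be heated with 1,3-dimethoxy-1-(trimethylsilyloxy)buta-1,3-diene A5 and worked up with mild acid. The product would be methyl 2-[(R)-2,13-bis[(tert-butyldimethylsilyl)oxy]tridecyl]-6-hydroxy-4-methoxybenzoate A6.
- In favour: the C8 phenol and the C6 methyl ether arrive directly and differentiated, with no halogen detour. One acidic operation on A6 (desilylation and lactonisation) should give the target. The stereocentre of A4 would come from epoxide-opening chemistry of known absolute sense. On these three points it is better than the chosen plan.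
- Against: A4 is a β-alkyl ynoate, a slow and hindered dienophile. A5 is a labile ketene acetal that tends to decompose or desilylate at the temperatures such a partner needs. The reaction is bimolecular, and regiochemistry rests on polarity alone.
- Comparison: both plans aromatise a [4+2] adduct, one by loss of methanol and silanol, the other by loss of CO2. The chosen plan has tether-enforced regiochemistry and an entropic advantage, but pays the ester rotamer penalty and needs high dilution. The alternative forms ring A only, while the chosen step forms rings A and B. If its cycloaddition were efficient the alternative would be the shorter route; its risk is concentrated in that one step.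

**Alternative 3:** The cut is C1–C8a. (R)-13-(Benzyloxy)-1-(3,5-dimethoxyphenyl)tridecan-2-yl dimethylcarbamate A7 would be activated with Tf2O and 2-chloropyridine. Ring A attacks the activated carbamate carbon ortho to the side chain, and hydrolysis of the cyclic iminium gives (R)-3-[11-(benzyloxy)undecyl]-6,8-dimethoxyisochroman-1-one A8. BCl3 could then remove the benzyl group and the C8 methyl group in one operation.
- In favour: ring A is bought, and the two ortho positions of the symmetric arene are equivalent, so regiochemistry is as secure as with the tether. The carbinol of A7 can be taken from the chiral pool, which is more dependable than step 5. The step runs cold and at normal concentration, operationally better than a dilute thermolysis.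
- Against: a strongly electrophilic activator meets an electron-rich arene and a benzyl ether. The activated secondary C–O bond may ionise or eliminate, with erosion of C3. The oxygen pattern is again differentiated only by a final demethylation.
- Comparison: the alternative forms one bond and one ring by electrophilic aromatic substitution; the chosen step forms two bonds and two rings by a pericyclic sequence. The post-key-step work is about equal (one or two operations against two), and the overall length should be similar. The chosen plan avoids strong electrophiles at the stereocentre but accepts a less certain reduction and a hot step.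

Key step: step 8

Assumption: in step 5 the pyranonylmethyl side of ketone 7 is taken to occupy the place an aryl group takes in the transfer-hydrogenation transition state, so the (R,R) catalyst is assigned to give (R)-8. The configuration should be confirmed on 8 by Mosher ester analysis, and the antipodal catalyst used if the sense is opposite.

## Route

Step 1
Reactants: 1 dodecane-1,12-diol
Product: 2 12-[(tert-butyldimethylsilyl)oxy]dodecan-1-ol
Conditions: NaH (1.0 equiv), THF, 0 °C → rt; TBSCl (1.0 equiv), rt
Reagents that add atoms: tert-butyldimethylsilyl chloride, CC(C)(C)[Si](C)(C)Cl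
Why: O-silylation of the monosodium alkoxide of a symmetric diol; the sparingly soluble monoalkoxide is silylated faster than it is converted to the dialkoxide, so the mono ether should predominate and unreacted diol is recoverable.

Step 2
Reactants: 2 12-[(tert-butyldimethylsilyl)oxy]dodecan-1-ol
Product: 3 12-[(tert-butyldimethylsilyl)oxy]dodecanal
Conditions: TEMPO (10 mol%), PhI(OAc)2 (1.1 equiv), CH2Cl2, rt
Reagents that add atoms: none
Why: Oxoammonium (TEMPO) oxidation of a primary alcohol, which stops at the aldehyde in anhydrous CH2Cl2; the silyl ether tolerates the acetic acid released.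

Step 3
Reactants: 4 4-methoxy-6-methyl-2H-pyran-2-one; 3 12-[(tert-butyldimethylsilyl)oxy]dodecanal
Product: 6 rac-6-[13-[(tert-butyldimethylsilyl)oxy]-2-hydroxytridecyl]-4-methoxy-2H-pyran-2-one, via 6-(lithiomethyl)-4-methoxy-2H-pyran-2-one 5 (not isolated)
Conditions: LiN(iPr)2 (1.1 equiv), THF, −78 °C; then 3, −78 °C; aq. NH4Cl
Reagents that add atoms: none
Why: Lateral (vinylogous) deprotonation of the C6 methyl group by the hindered amide gives the extended dienolate 5, which adds to the aldehyde through its exocyclic carbon (vinylogous aldol addition); the new carbinol centre is racemic, which does not matter because step 4 oxidises it.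

Step 4
Reactants: 6 rac-6-[13-[(tert-butyldimethylsilyl)oxy]-2-hydroxytridecyl]-4-methoxy-2H-pyran-2-one
Product: 7 6-[13-[(tert-butyldimethylsilyl)oxy]-2-oxotridecyl]-4-methoxy-2H-pyran-2-one
Conditions: Dess–Martin periodinane (1.2 equiv), NaHCO3, CH2Cl2, 0 °C → rt
Reagents that add atoms: none
Why: Dess–Martin oxidation of a secondary alcohol under buffered, non-basic conditions, which should avoid dehydration of the β-hydroxy pyranone; a small excess only, so the activated methylene of 7 is not oxidised further.

Step 5
Reactants: 7 6-[13-[(tert-butyldimethylsilyl)oxy]-2-oxotridecyl]-4-methoxy-2H-pyran-2-one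
Product: 8 (R)-6-[13-[(tert-butyldimethylsilyl)oxy]-2-hydroxytridecyl]-4-methoxy-2H-pyran-2-one
Conditions: RuCl[(R,R)-TsDPEN](p-cymene) (2 mol%), HCO2H/Et3N (5:2), EtOAc, rt
Reagents that add atoms: none
Why: Asymmetric transfer hydrogenation by concerted outer-sphere delivery of hydride from ruthenium and a proton from the ligand NH; the C3 stereocentre is set here by the catalyst, the pyranonylmethyl side with its π system and ring oxygen playing the part of the aryl group of an aryl alkyl ketone (a vinylogous β-keto ester). The mildly acidic medium leaves the pyranone and the silyl ether intact.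

Step 6
Reactants: 9 propiolic acid
Product: 10 3-bromoprop-2-ynoic acid
Conditions: NBS (1.1 equiv), AgNO3 (10 mol%), acetone, rt, dark
Reagents that add atoms: N-bromosuccinimide, O=C1CCC(=O)N1Br
Why: Silver-catalysed bromination of a terminal alkyne through the silver acetylide; doing it on the free acid keeps electrophilic bromine away from the pyranone. The acid is used promptly and is not heated.

Step 7
Reactants: 8 (R)-6-[13-[(tert-butyldimethylsilyl)oxy]-2-hydroxytridecyl]-4-methoxy-2H-pyran-2-one; 10 3-bromoprop-2-ynoic acid
Product: 11 (R)-13-[(tert-butyldimethylsilyl)oxy]-1-(4-methoxy-2-oxo-2H-pyran-6-yl)tridecan-2-yl 3-bromoprop-2-ynoate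
Conditions: DIC (1.3 equiv), DMAP (2 mol%), CH2Cl2, −20 → 0 °C
Reagents that add atoms: none
Why: Carbodiimide (Steglich-type) esterification in which the C3–O bond is not broken, so the R configuration is retained; only a trace of DMAP at low temperature is used, because the bromoalkynoate accepts nucleophiles and the C4 methylene of 11 is acidic with a good leaving group next to it.

Step 8
Reactants: 11 (R)-13-[(tert-butyldimethylsilyl)oxy]-1-(4-methoxy-2-oxo-2H-pyran-6-yl)tridecan-2-yl 3-bromoprop-2-ynoate
Product: 13 (R)-8-bromo-3-[11-[(tert-butyldimethylsilyl)oxy]undecyl]-6-methoxyisochroman-1-one, via oxabicyclo[2.2.2]octadienone cycloadduct 12 (not isolated)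
Conditions: PhMe (0.005 M, degassed), BHT (10 mol%), sealed vessel, 150 °C (raised stepwise from 110 °C)
Reagents that add atoms: none
Why: This is the intramolecular Diels–Alder addition of a 2-pyranone to a tethered alkyne followed by cycloreversion, a known sequence applied here to an ynoate ester tether. Once the ester has rotated into its less stable, lactone-like rotamer, the pyranone diene C3=C4–C5=C6 adds to the bromoalkyne: pyranone C6 bonds to the ester-bearing alkyne carbon (the C4a–C8a bond) and pyranone C3 to the bromine-bearing carbon (the C7–C8 bond), giving bridged adduct 12. Ring B closes in the fused mode of a type 1 intramolecular cycloaddition with a four-atom tether (C4, C3, O2, C1), as a six-membered lactone annulated across C4a–C8a. Ring A closes through the same two bonds as a cyclohexadiene bridged by O–C(=O), and becomes aromatic when 12 loses CO2 in an irreversible retro-[4+2] step. No stereocentre is created (the bridgeheads of 12 vanish on aromatisation) and the C3–O bond is untouched, so the R configuration is carried through. Regioselectivity is secured twice: the short tether allows only the pairing of C6 with the α-carbon, and polarity agrees, since the nucleophilic pyranone C3 (β to the 4-methoxy group) meets the electrophilic β-carbon of the ynoate. Intramolecular reaction must win over dimerisation and conjugate addition, which the high dilution and the radical inhibitor are meant to secure. The 4-methoxy group raises the diene and the ester lowers the alkyne, which should keep the temperature within what the silyl ether and the product aryl bromide tolerate.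

Step 9
Reactants: 13 (R)-8-bromo-3-[11-[(tert-butyldimethylsilyl)oxy]undecyl]-6-methoxyisochroman-1-one
Product: 15 (R)-3-[11-[(tert-butyldimethylsilyl)oxy]undecyl]-8-hydroxy-6-methoxyisochroman-1-one, via pinacol C8-boronate 14 (not isolated)
Conditions: Pd(dppf)Cl2 (5 mol%), B2pin2, KOAc, 1,4-dioxane, 85 °C; then NaBO3·4H2O, THF/H2O, rt
Reagents that add atoms: bis(pinacolato)diboron, CC1(C)OB(OC1(C)C)B1OC(C)(C)C(C)(C)O1 (boron and pinacolate of 14 only); sodium perborate tetrahydrate, written as its peroxoborate salt [Na+].[Na+].O[B-]1(O)OO[B-](O)(O)OO1 (the phenol oxygen of 15)
Why: Miyaura borylation (oxidative addition of zerovalent palladium into C8–Br, transmetalation from acetate-activated diboron, reductive elimination) followed by oxidation of the C–B bond with aryl migration to oxygen; acetate and perborate are mild enough to leave the lactone and the silyl ether, and running both in one pot keeps the bromine handle to a single step.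

Step 10
Reactants: 15 (R)-3-[11-[(tert-butyldimethylsilyl)oxy]undecyl]-8-hydroxy-6-methoxyisochroman-1-one
Product: 16 (R)-8-hydroxy-3-(11-hydroxyundecyl)-6-methoxyisochroman-1-one
Conditions: 1 M aq. HCl, THF, rt
Reagents that add atoms: none
Why: Acid-catalysed hydrolysis of a primary silyl ether; under acid the lactone is the stable form of the hydroxy acid and C3, an unactivated carbinol carbon, cannot epimerise.

## Compound list

1 | dodecane-1,12-diol | OCCCCCCCCCCCCO | starting material
2 | 12-[(tert-butyldimethylsilyl)oxy]dodecan-1-ol | CC(C)(C)[Si](C)(C)OCCCCCCCCCCCCO | intermediate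
3 | 12-[(tert-butyldimethylsilyl)oxy]dodecanal | CC(C)(C)[Si](C)(C)OCCCCCCCCCCCC=O | intermediate
4 | 4-methoxy-6-methyl-2H-pyran-2-one | COC1=CC(=O)OC(C)=C1 | starting material
5 | 6-(lithiomethyl)-4-methoxy-2H-pyran-2-one (extended lithium dienolate) | [Li]CC1=CC(OC)=CC(=O)O1 | intermediate (not isolated)
6 | rac-6-[13-[(tert-butyldimethylsilyl)oxy]-2-hydroxytridecyl]-4-methoxy-2H-pyran-2-one | COC1=CC(=O)OC(CC(O)CCCCCCCCCCCO[Si](C)(C)C(C)(C)C)=C1 | intermediate
7 | 6-[13-[(tert-butyldimethylsilyl)oxy]-2-oxotridecyl]-4-methoxy-2H-pyran-2-one | COC1=CC(=O)OC(CC(=O)CCCCCCCCCCCO[Si](C)(C)C(C)(C)C)=C1 | intermediate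
8 | (R)-6-[13-[(tert-butyldimethylsilyl)oxy]-2-hydroxytridecyl]-4-methoxy-2H-pyran-2-one | COC1=CC(=O)OC(C[C@H](O)CCCCCCCCCCCO[Si](C)(C)C(C)(C)C)=C1 | intermediate
9 | propiolic acid (prop-2-ynoic acid) | C#CC(=O)O | starting material
10 | 3-bromoprop-2-ynoic acid | OC(=O)C#CBr | intermediate
11 | (R)-13-[(tert-butyldimethylsilyl)oxy]-1-(4-methoxy-2-oxo-2H-pyran-6-yl)tridecan-2-yl 3-bromoprop-2-ynoate | COC1=CC(=O)OC(C[C@H](OC(=O)C#CBr)CCCCCCCCCCCO[Si](C)(C)C(C)(C)C)=C1 | intermediate (key-step precursor)
12 | 5-bromo-8-methoxy-2-oxabicyclo[2.2.2]octa-5,7-dien-3-one whose C1 and C6 are spanned by CH2–CH[(CH2)11OTBS]–O–C(=O) (R at the carbinol carbon; either configuration of the bridgehead pair) | O=C1O[C@H](CCCCCCCCCCCO[Si](C)(C)C(C)(C)C)CC23OC(=O)C(C(OC)=C2)C(Br)=C13 | intermediate (not isolated)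
13 | (R)-8-bromo-3-[11-[(tert-butyldimethylsilyl)oxy]undecyl]-6-methoxyisochroman-1-one | COc1cc(Br)c2c(c1)C[C@@H](CCCCCCCCCCCO[Si](C)(C)C(C)(C)C)OC2=O | intermediate (key-step product)
14 | (R)-3-[11-[(tert-butyldimethylsilyl)oxy]undecyl]-6-methoxy-8-(4,4,5,5-tetramethyl-1,3,2-dioxaborolan-2-yl)isochroman-1-one | COc1cc(B3OC(C)(C)C(C)(C)O3)c2c(c1)C[C@@H](CCCCCCCCCCCO[Si](C)(C)C(C)(C)C)OC2=O | intermediate (not isolated)
15 | (R)-3-[11-[(tert-butyldimethylsilyl)oxy]undecyl]-8-hydroxy-6-methoxyisochroman-1-one | COc1cc(O)c2c(c1)C[C@@H](CCCCCCCCCCCO[Si](C)(C)C(C)(C)C)OC2=O | intermediate
16 | (R)-8-hydroxy-3-(11-hydroxyundecyl)-6-methoxyisochroman-1-one | COc1cc(O)c2c(c1)C[C@@H](CCCCCCCCCCCO)OC2=O | target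

## Step count and least certain steps

Total: 10 steps. Longest linear sequence: 9 steps (steps 1–5 and 7–10, from 1); step 6 is a one-step branch.

**Step 8 (key step).** The most likely failure is that cycloaddition, slowed by the need to populate the unfavoured ester rotamer, is outrun by thermal decomposition or oligomerisation of the bromoalkynoate, or by elimination of bromopropiolic acid across C3–C4. The fallback uses the same pyranone-to-arene chemistry without the tether, which is known, and closes the lactone afterwards; it sets out from 8 and returns at 13. Alcohol 8 is silylated (TBSCl, imidazole, DMF) to (R)-6-[2,13-bis[(tert-butyldimethylsilyl)oxy]tridecyl]-4-methoxy-2H-pyran-2-one F1. F1 is heated in xylene at 140–160 °C with an excess of methyl 3-bromoprop-2-ynoate F2 (made from methyl propiolate with NBS and catalytic AgNO3). Polarity alone then directs pyranone C3 to the bromine-bearing carbon, and loss of CO2 should give methyl (R)-2-bromo-6-[2,13-bis[(tert-butyldimethylsilyl)oxy]tridecyl]-4-methoxybenzoate F3. TsOH·H2O in MeOH, then warm toluene, removes both silyl groups and closes the lactone to (R)-8-bromo-3-(11-hydroxyundecyl)-6-methoxyisochroman-1-one F4, which is re-silylated (TBSCl, imidazole) to 13.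

**Step 5.** The likely problem is poor facial selectivity, because both sides of the ketone begin with a methylene group and the catalyst must tell them apart by a remote π system; the sense of induction is also an assumption. The fallback moves the reduction to an ynone, where the alkynyl group directs reliably; it sets out from 4 (through 5) and returns at 8. Undec-10-yn-1-ol is silylated to tert-butyldimethyl(undec-10-yn-1-yloxy)silane F5 and formylated (n-BuLi, then DMF, −78 °C) to 12-[(tert-butyldimethylsilyl)oxy]dodec-2-ynal F6. Dienolate 5 adds to F6 to give rac-6-[13-[(tert-butyldimethylsilyl)oxy]-2-hydroxytridec-3-yn-1-yl]-4-methoxy-2H-pyran-2-one F7, and MnO2 oxidation gives 6-[13-[(tert-butyldimethylsilyl)oxy]-2-oxotridec-3-yn-1-yl]-4-methoxy-2H-pyran-2-one F8. RuCl[(S,S)-TsDPEN](p-cymene) in i-PrOH should reduce F8 to (S)-6-[13-[(tert-butyldimethylsilyl)oxy]-2-hydroxytridec-3-yn-1-yl]-4-methoxy-2H-pyran-2-one F9. Hydrogenation of the triple bond (H2, Pd/C, EtOAc, stopped at two equivalents) gives 8; the descriptor changes from S to R only because the alkyl group no longer outranks the pyranonylmethyl group.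

**Step 7.** The likely problems are conjugate addition of the nucleophilic catalyst or the alcohol to the activated bromoalkynoate, and base-induced elimination of the new ester. The fallback changes the order of bond formation; it sets out from 8 (with 9) and returns at 11. Alcohol 8 is esterified with propiolic acid 9 (DIC, CH2Cl2, −20 °C) to (R)-13-[(tert-butyldimethylsilyl)oxy]-1-(4-methoxy-2-oxo-2H-pyran-6-yl)tridecan-2-yl prop-2-ynoate F10. The terminal alkyne is then brominated with one equivalent of NBS and catalytic AgNO3 in acetone, where the silver acetylide pathway should outpace attack of bromine at pyranone C3.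

**Step 9.** The likely problems are reductive loss of bromine during borylation of the bromide next to the lactone carbonyl, and lactone opening in the oxidation. The fallback replaces the boron detour by a direct C–O coupling with a hydroxide surrogate; it sets out from 13 and returns at 15. Bromide 13 is coupled with (E)-benzaldoxime (Pd2(dba)3, tBuBrettPhos, Cs2CO3, DMF, 80 °C) to give (R)-8-[[(E)-benzylideneamino]oxy]-3-[11-[(tert-butyldimethylsilyl)oxy]undecyl]-6-methoxyisochroman-1-one F11, which fragments in the flask under the carbonate base to 15 and benzonitrile.

## Further compounds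

F1 | step 8 | (R)-6-[2,13-bis[(tert-butyldimethylsilyl)oxy]tridecyl]-4-methoxy-2H-pyran-2-one | COC1=CC(=O)OC(C[C@H](O[Si](C)(C)C(C)(C)C)CCCCCCCCCCCO[Si](C)(C)C(C)(C)C)=C1
F2 | step 8 | methyl 3-bromoprop-2-ynoate | COC(=O)C#CBr
F3 | step 8 | methyl (R)-2-bromo-6-[2,13-bis[(tert-butyldimethylsilyl)oxy]tridecyl]-4-methoxybenzoate | COC(=O)c1c(Br)cc(OC)cc1C[C@H](O[Si](C)(C)C(C)(C)C)CCCCCCCCCCCO[Si](C)(C)C(C)(C)C
F4 | step 8 | (R)-8-bromo-3-(11-hydroxyundecyl)-6-methoxyisochroman-1-one | COc1cc(Br)c2c(c1)C[C@@H](CCCCCCCCCCCO)OC2=O
F5 | step 5 | tert-butyldimethyl(undec-10-yn-1-yloxy)silane | C#CCCCCCCCCCO[Si](C)(C)C(C)(C)C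
F6 | step 5 | 12-[(tert-butyldimethylsilyl)oxy]dodec-2-ynal | O=CC#CCCCCCCCCCO[Si](C)(C)C(C)(C)C
F7 | step 5 | rac-6-[13-[(tert-butyldimethylsilyl)oxy]-2-hydroxytridec-3-yn-1-yl]-4-methoxy-2H-pyran-2-one | COC1=CC(=O)OC(CC(O)C#CCCCCCCCCCO[Si](C)(C)C(C)(C)C)=C1
F8 | step 5 | 6-[13-[(tert-butyldimethylsilyl)oxy]-2-oxotridec-3-yn-1-yl]-4-methoxy-2H-pyran-2-one | COC1=CC(=O)OC(CC(=O)C#CCCCCCCCCCO[Si](C)(C)C(C)(C)C)=C1
F9 | step 5 | (S)-6-[13-[(tert-butyldimethylsilyl)oxy]-2-hydroxytridec-3-yn-1-yl]-4-methoxy-2H-pyran-2-one | COC1=CC(=O)OC(C[C@H](O)C#CCCCCCCCCCO[Si](C)(C)C(C)(C)C)=C1
F10 | step 7 | (R)-13-[(tert-butyldimethylsilyl)oxy]-1-(4-methoxy-2-oxo-2H-pyran-6-yl)tridecan-2-yl prop-2-ynoate | COC1=CC(=O)OC(C[C@H](OC(=O)C#C)CCCCCCCCCCCO[Si](C)(C)C(C)(C)C)=C1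
F11 | step 9 | (R)-8-[[(E)-benzylideneamino]oxy]-3-[11-[(tert-butyldimethylsilyl)oxy]undecyl]-6-methoxyisochroman-1-one | COc1cc(O/N=C/c3ccccc3)c2c(c1)C[C@@H](CCCCCCCCCCCO[Si](C)(C)C(C)(C)C)OC2=O
A1 | alternative 1 | 2-(buta-2,3-dien-1-yl)-4,6-dimethoxybenzoic acid | OC(=O)c1c(OC)cc(OC)cc1CC=C=C
A2 | alternative 1 | (S)-6,8-dimethoxy-3-vinylisochroman-1-one | COc1cc(OC)c2c(c1)C[C@@H](C=C)OC2=O
A3 | alternative 1 | undec-10-en-1-ol | C=CCCCCCCCCCO
A4 | alternative 2 | methyl (R)-5,16-bis[(tert-butyldimethylsilyl)oxy]hexadec-2-ynoate | COC(=O)C#CC[C@H](O[Si](C)(C)C(C)(C)C)CCCCCCCCCCCO[Si](C)(C)C(C)(C)C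
A5 | alternative 2 | 1,3-dimethoxy-1-(trimethylsilyloxy)buta-1,3-diene | C=C(OC)C=C(OC)O[Si](C)(C)C
A6 | alternative 2 | methyl 2-[(R)-2,13-bis[(tert-butyldimethylsilyl)oxy]tridecyl]-6-hydroxy-4-methoxybenzoate | COC(=O)c1c(O)cc(OC)cc1C[C@H](O[Si](C)(C)C(C)(C)C)CCCCCCCCCCCO[Si](C)(C)C(C)(C)C
A7 | alternative 3 | (R)-13-(benzyloxy)-1-(3,5-dimethoxyphenyl)tridecan-2-yl dimethylcarbamate | COc1cc(OC)cc(C[C@H](OC(=O)N(C)C)CCCCCCCCCCCOCc2ccccc2)c1
A8 | alternative 3 | (R)-3-[11-(benzyloxy)undecyl]-6,8-dimethoxyisochroman-1-one | COc1cc(OC)c2c(c1)C[C@@H](CCCCCCCCCCCOCc1ccccc1)OC2=O
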